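4 questions stand on this flask, each read at 50% conversion of the substrate.

substrate 0.0010 M; partner 2.50 equiv; free catalyst 0.05 mol%

    substrate + free catalyst ⇌ free catalyst + open intermediate (K1 = 1.11, k1 = 1.09 × 10⁶ L mol⁻¹ s⁻¹)
    free catalyst + open intermediate ⇌ catalyst intermediate (K2 = 1900 L mol⁻¹, k2 = 4.87 × 10⁵ L mol⁻¹ s⁻¹)
    partner + catalyst intermediate → free catalyst + product (k3 = 6.74 × 10⁵ L mol⁻¹ s⁻¹)
    free catalyst ⇌ dormant form (K4 = 4.3, k4 = 0.148 s⁻¹)

- the form that holds most of the catalyst when 50% of the substrate are converted (catalyst intermediate / dormant form / free catalyst)
- its share of the catalyst then
- factor on the rate of making product when 50% of the substrate are converted if partner is charged twice over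
- factor on the rate when 50% of the substrate are converted if free catalyst is charged at 0.25 mol% instead

Free catalyst passes to dormant form and back, and the two directions together close on their balance at the drift constant:

λ = 0.148 s⁻¹ × (1 + 1/4.3) = 0.182 s⁻¹

This drift constant gives the working share w, the part of the catalyst charged that is not dormant:

w(t) = w∞ + (1 − w∞) × exp(−λt), with w∞ = 1/(1 + 4.3) = 18.9%

The share needs a time. Substrate meets free catalyst, taken at its charge, at a pseudo-first-order constant of 0.545 s⁻¹, so a first estimate is:

t = ln(2)/g = 1.27 s

But that step runs back. Without a drain, c(substrate) levels at 47.4% of its charge, so the mark lies close to that level: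

t = ln((1 − 47.4%)/(50% − 47.4%)) / (g × (1 + 1/1.11)) = 2.90 s

That is later than the first estimate. Two objections remain: the shrinking free catalyst stretches this time, and the partner's drain on open intermediate shortens it. They pull in opposite directions, so 2.90 s stands as the working figure, and it gives w = 66.7%.

Yet not all working catalyst is free. Counting all converted substrate as open intermediate, with the partner as charged, gives a high estimate of the ratio of the two forms:

c(catalyst intermediate)/c(free catalyst) ≈ 0.125

Free catalyst is therefore reckoned at about 59.2% to 66.7% of the catalyst, more than the 33.3% reckoned as dormant. This makes free catalyst the resting state of the round. The reckoning by hand stops there.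

The forecast gives free catalyst at 64%, with a factor of 1.09 for the partner and 6.7 for the loading, the second since “the point is reached even earlier, with less catalyst lost to the dormant form”.

The flask reaches the mark at 2.75 s and holds free catalyst at 63.5%, beside 30.2% dormant form and 6.26% catalyst intermediate; twice the partner gives a factor of 1.11, and the higher loading 6.71. At 2.75 s the working share reckons to 68.0%, and the non-dormant forms read 69.8%. The flask at 0.25 mol% carries 5.00 times the catalyst; if its time to the mark shortens by that factor, its working share is 92.3%, which turns 5.00 into 6.79, and the rate of that flask stands at 6.71 times.

The constants come from no measurement; the result is computed.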